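**Retrosynthetic overview**
1. The target is reached from one keto-pyranone adduct by late adjustments only: ketone reduction, acetylation, Barton–McCombie removal of a cyclopentanone oxygen, unmasking of an allyl acetal and lactol oxidation.
2. Key bond (quaternary C1 of the hydroazulene to C5 of the future lactone): Mukaiyama–Michael addition of a tetrasubstituted hydroazulenone enol silane to (R)-2-(allyloxy)-2H-pyran-3(6H)-one, followed in the same flask by hydroxymethylation of the new enol silane.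
3. The pyranone comes from D-arabinose (Fischer glycoside, Corey–Winter olefination, MnO2); its ring becomes the lactone ring.
4. The hydroazulenone comes from a Prins–pinacol ring-enlarging cyclopentane annulation of a 1-propenylcyclohexanol thioacetal, itself from (S)-2-allyl-3,3-dimethylcyclohexanone (cuprate addition to 3-methylcyclohexenone, Pd asymmetric allylation).
5. Ring order: cyclohexane (bought), then the seven- and five-membered carbocycles together in one step, then coupling to the preformed pyran, then lactone by oxidation.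

Assumption: locants are oxane O1, C2 (acetal, later C=O), C3, C4, C5, C6 and decahydroazulene C1 (quaternary), C2, C3, C3a, C4 (gem-dimethyl), C8 (methylidene), C8a; centres that are erased later (C1/C2 in 10–13, C2 in 24/25, the anomeric carbon in 28) are left undefined.

**Step 1**
Reactants: 1 3-methylcyclohex-2-en-1-one
Product: 3 allyl 3,3-dimethylcyclohex-1-en-1-yl carbonate, via lithium enolate 2 (not isolated)
Conditions: Me2CuLi (from MeLi, CuI), Et2O, 0 °C; then ClCO2CH2CH=CH2, THF, TMEDA, −78 °C to rt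
Reagents that add atoms: lithium dimethylcuprate [Li+].C[Cu-]C; allyl chloroformate C=CCOC(=O)Cl
Why: Conjugate addition of the Gilman reagent builds the gem-dimethyl carbon and a regiodefined enolate, which is O-acylated by the chloroformate to the enol carbonate (no stereocentre yet).

**Step 2**
Reactants: 3 allyl 3,3-dimethylcyclohex-1-en-1-yl carbonate
Product: 4 (S)-2-allyl-3,3-dimethylcyclohexan-1-one
Conditions: Pd2(dba)3·CHCl3 (2.5 mol %), (R,R)-ANDEN-phenyl Trost ligand (5.5 mol %), 1,4-dioxane, rt (the (S,S)-ligand is used instead if chiral GC shows the (R)-ketone)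
Reagents that add atoms: none
Why: Decarboxylative asymmetric allylic alkylation (Tsuji–Trost type) through a zerovalent palladium π-allyl/enolate ion pair, in which the chiral diphosphine pocket selects the enolate face and sets the α-stereocentre.

**Step 3**
Reactants: 4 (S)-2-allyl-3,3-dimethylcyclohexan-1-one
Product: 5 (S)-2-(2,2-dimethyl-6-oxocyclohexyl)acetaldehyde
Conditions: O3, CH2Cl2/MeOH, −78 °C; then PPh3, −78 °C to rt
Reagents that add atoms: ozone [O-][O+]=O
Why: Ozonolysis with reductive work-up cleaves the only C=C to the aldehyde under neutral, cold conditions that leave the α-stereocentre untouched.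

**Step 4**
Reactants: 5 (S)-2-(2,2-dimethyl-6-oxocyclohexyl)acetaldehyde
Product: 6 (S)-2-[2,2-bis(phenylsulfanyl)ethyl]-3,3-dimethylcyclohexan-1-one
Conditions: PhSH (2.2 equiv), BF3·OEt2 (0.3 equiv), CH2Cl2, −30 to 0 °C
Reagents that add atoms: thiophenol Sc1ccccc1
Why: Lewis-acid thioacetalisation is chemoselective for the unhindered aldehyde over the congested ketone.

**Step 5**
Reactants: 6 (S)-2-[2,2-bis(phenylsulfanyl)ethyl]-3,3-dimethylcyclohexan-1-one
Product: 7 (1S,2S)-2-[2,2-bis(phenylsulfanyl)ethyl]-3,3-dimethyl-1-[(Z)-prop-1-enyl]cyclohexan-1-ol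
Conditions: (Z)-MeCH=CHBr, t-BuLi (2 equiv), Et2O, −78 °C; CeCl3, THF, −78 °C; then 6, −78 °C; aq. NH4Cl
Reagents that add atoms: (Z)-1-bromoprop-1-ene C/C=C\Br
Why: 1,2-Addition of a non-basic alkenylcerium reagent (Imamoto conditions) to the enolisable ketone, with equatorial attack giving mainly the alkenyl group trans to the side chain; this carbinol carbon becomes a carbonyl in step 7, so its configuration is not critical.

**Step 6**
Reactants: 7 (1S,2S)-2-[2,2-bis(phenylsulfanyl)ethyl]-3,3-dimethyl-1-[(Z)-prop-1-enyl]cyclohexan-1-ol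
Product: 8 trimethylsilyl ether of 7
Conditions: Me3SiOTf, 2,6-lutidine, CH2Cl2, −78 to 0 °C
Reagents that add atoms: trimethylsilyl triflate C[Si](C)(C)OS(=O)(=O)C(F)(F)F
Why: Silylation of the tertiary alcohol stops the oxygen from trapping the thionium ion and supplies the silyloxy terminator for the pinacol shift.

**Step 7**
Reactants: 8 trimethylsilyl ether of 7
Product: 10 (3aR,8aR)-1,4,4-trimethyl-2-(phenylsulfanyl)decahydroazulen-8-one, via thionium ion 9 (not isolated)
Conditions: [Me2S–SMe]BF4 (1.3 equiv), CH2Cl2, −45 to 0 °C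
Reagents that add atoms: none
Why: Prins–pinacol ring-enlarging cyclopentane annulation: the thionium ion attacks the propenyl group in a six-ring Prins closure, and the β-silyloxy cation triggers a suprafacial 1,2-shift of the ring bond with retention, giving the seven-membered ketone and the cis ring fusion (C8a set here).

**Step 8**
Reactants: 10 (3aR,8aR)-1,4,4-trimethyl-2-(phenylsulfanyl)decahydroazulen-8-one
Product: 11 (3aR,8aR)-1,4,4-trimethyl-8-methylidene-2-(phenylsulfanyl)decahydroazulene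
Conditions: Zn, CH2Br2, TiCl4, THF; then 10, CH2Cl2, 0 °C to rt
Reagents that add atoms: dibromomethane BrCBr
Why: Takai–Lombardo methylenation is non-basic, so the hindered ketone becomes the exocyclic alkene without epimerising the adjacent ring-fusion centre; the sulfide is tolerated.

**Step 9**
Reactants: 11 (3aR,8aR)-1,4,4-trimethyl-8-methylidene-2-(phenylsulfanyl)decahydroazulene
Product: 13 (3aR,8aR)-1,4,4-trimethyl-8-methylidenedecahydroazulen-2-one, via α-chloro sulfide 12 (not isolated)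
Conditions: NCS (1.05 equiv), CH2Cl2, 0 °C; then CuO, CuCl2·2H2O, acetone/H2O, 40 °C
Reagents that add atoms: water O; N-chlorosuccinimide O=C1CCC(=O)N1Cl (its chlorine is carried only by 12)
Why: Pummerer-type α-chlorination of the sulfide followed by copper-assisted hydrolysis of the α-chloro sulfide unmasks the cyclopentanone; the alkene is inert to NCS.

**Step 10**
Reactants: 13 (3aR,8aR)-1,4,4-trimethyl-8-methylidenedecahydroazulen-2-one
Product: 14 (3aR,8aS)-1,4,4-trimethyl-8-methylidene-2-(trimethylsilyloxy)-3,3a,4,5,6,7,8,8a-octahydroazulene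
Conditions: Me3SiCl, NaI, Et3N, MeCN, rt (equilibrating)
Reagents that add atoms: chlorotrimethylsilane C[Si](C)(C)Cl
Why: Silyl enol ether formation under thermodynamic control gives the tetrasubstituted enol silane, fixing C1 as the nucleophilic carbon (any minor regioisomer gives a separable adduct later).

**Step 11**
Reactants: 15 D-arabinose
Product: 16 allyl β-D-arabinopyranoside
Conditions: allyl alcohol (solvent), AcCl (0.3 equiv, source of HCl), 50 °C; crystallise
Reagents that add atoms: allyl alcohol C=CCO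
Why: Fischer glycosidation under thermodynamic control gives the crystalline β-pyranoside (axial allyloxy, anomeric effect), fixing the (R) acetal carbon that later steers the Michael addition.

**Step 12**
Reactants: 16 allyl β-D-arabinopyranoside
Product: 17 allyl 3,4-O-thiocarbonyl-β-D-arabinopyranoside
Conditions: 1,1'-thiocarbonyldiimidazole (1.05 equiv), THF, reflux
Reagents that add atoms: 1,1'-thiocarbonyldiimidazole S=C(n1ccnc1)n1ccnc1
Why: A five-membered cyclic thionocarbonate can close only across the cis 3,4-diol, so the trans 2-OH stays free.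

**Step 13**
Reactants: 17 allyl 3,4-O-thiocarbonyl-β-D-arabinopyranoside
Product: 18 (2R,3S)-2-(allyloxy)-3,6-dihydro-2H-pyran-3-ol
Conditions: P(OMe)3, 110 °C
Reagents that add atoms: none
Why: Corey–Winter olefination extrudes CO2 and sulfur from the thionocarbonate to give the ring alkene.

**Step 14**
Reactants: 18 (2R,3S)-2-(allyloxy)-3,6-dihydro-2H-pyran-3-ol
Product: 19 (R)-2-(allyloxy)-2H-pyran-3(6H)-one
Conditions: MnO2 (activated, excess), CH2Cl2, rt; used fresh, kept away from amines
Reagents that add atoms: none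
Why: Allylic alcohol oxidation by MnO2 is neutral, so the acetal centre next to the new carbonyl is not epimerised.

**Step 15**
Reactants: 14 (3aR,8aS)-1,4,4-trimethyl-8-methylidene-2-(trimethylsilyloxy)-3,3a,4,5,6,7,8,8a-octahydroazulene; 19 (R)-2-(allyloxy)-2H-pyran-3(6H)-one
Product: 21 (2R,4R,5R)-2-(allyloxy)-4-(hydroxymethyl)-5-[(1R,3aR,8aS)-1,4,4-trimethyl-8-methylidene-2-oxodecahydroazulen-1-yl]oxan-3-one, via silyl enol ether adduct 20 (not isolated)
Conditions: 19 (1.3 equiv), Me3SiNTf2 (5 mol %), CH2Cl2, −78 °C; then 2,6-lutidine (10 mol %), THF, 37 % aq. HCHO, Yb(OTf)3 (10 mol %), 0 °C to rt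
Reagents that add atoms: formaldehyde C=O
Why: Mukaiyama–Michael addition in which the enol silane attacks C5 of the silyl-activated enone from its convex face (syn to the ring-fusion hydrogens, setting C1) and anti to the pseudo-axial allyloxy group (setting C5), after which silyl transfer gives enol silane 20 and its Lewis-acid-catalysed aqueous aldol with formaldehyde places CH2OH on C4 trans to the C5 substituent, which is also the equatorial, thermodynamic position.

**Step 16**
Reactants: 21 (2R,4R,5R)-2-(allyloxy)-4-(hydroxymethyl)-5-[(1R,3aR,8aS)-1,4,4-trimethyl-8-methylidene-2-oxodecahydroazulen-1-yl]oxan-3-one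
Product: 22 (2R,3S,4R,5R)-2-(allyloxy)-4-(hydroxymethyl)-5-[(1R,3aR,8aS)-1,4,4-trimethyl-8-methylidene-2-oxodecahydroazulen-1-yl]oxan-3-ol
Conditions: Li[HB(s-Bu)3] (L-Selectride, 2.2 equiv), THF, −78 °C; aq. NH4Cl
Reagents that add atoms: none
Why: Hydride reduction of a 2-alkoxyoxan-3-one flanked by two equatorial substituents, where the bulky borohydride attacks equatorially to give the axial alcohol cis to both neighbours (the β-mannoside-type outcome), and the activated α,α-dioxygenated ketone should react well before the hindered cyclopentanone at −78 °C.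

**Step 17**
Reactants: 22 (2R,3S,4R,5R)-2-(allyloxy)-4-(hydroxymethyl)-5-[(1R,3aR,8aS)-1,4,4-trimethyl-8-methylidene-2-oxodecahydroazulen-1-yl]oxan-3-ol
Product: 23 (2R,3S,4R,5R)-4-(acetoxymethyl)-2-(allyloxy)-5-[(1R,3aR,8aS)-1,4,4-trimethyl-8-methylidene-2-oxodecahydroazulen-1-yl]oxan-3-yl acetate
Conditions: Ac2O, pyridine, DMAP (cat.), CH2Cl2, 0 °C to rt
Reagents that add atoms: acetic anhydride CC(=O)OC(C)=O
Why: Standard acylation installs both acetates of the target at once, before any ring oxygen is freed, so no lactone isomer can form later.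

**Step 18**
Reactants: 23 (2R,3S,4R,5R)-4-(acetoxymethyl)-2-(allyloxy)-5-[(1R,3aR,8aS)-1,4,4-trimethyl-8-methylidene-2-oxodecahydroazulen-1-yl]oxan-3-yl acetate
Product: 24 (2R,3S,4R,5R)-4-(acetoxymethyl)-2-(allyloxy)-5-[(1R,3aR,8aS)-2-hydroxy-1,4,4-trimethyl-8-methylidenedecahydroazulen-1-yl]oxan-3-yl acetate
Conditions: NaBH4, CeCl3·7H2O, MeOH, −20 °C
Reagents that add atoms: none
Why: Luche-type borohydride reduction of the remaining ketone leaves the acetates alone; the new carbinol configuration is irrelevant because the oxygen is removed next.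

**Step 19**
Reactants: 24 (2R,3S,4R,5R)-4-(acetoxymethyl)-2-(allyloxy)-5-[(1R,3aR,8aS)-2-hydroxy-1,4,4-trimethyl-8-methylidenedecahydroazulen-1-yl]oxan-3-yl acetate
Product: 25 O-phenyl thionocarbonate of 24
Conditions: PhOC(S)Cl, pyridine, DMAP, CH2Cl2, rt
Reagents that add atoms: O-phenyl chlorothionoformate S=C(Cl)Oc1ccccc1
Why: Thioacylation under neutral conditions (no alkoxide, so no acetate migration) gives the radical precursor.

**Step 20**
Reactants: 25 O-phenyl thionocarbonate of 24
Product: 26 (2R,3S,4R,5R)-4-(acetoxymethyl)-2-(allyloxy)-5-[(1R,3aR,8aS)-1,4,4-trimethyl-8-methylidenedecahydroazulen-1-yl]oxan-3-yl acetate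
Conditions: Bu3SnH (2 equiv), AIBN, toluene, 100 °C
Reagents that add atoms: none
Why: Barton–McCombie radical deoxygenation turns the former ketone carbon into CH2; the secondary radical has no favourable cyclisation onto either alkene.

**Step 21**
Reactants: 26 (2R,3S,4R,5R)-4-(acetoxymethyl)-2-(allyloxy)-5-[(1R,3aR,8aS)-1,4,4-trimethyl-8-methylidenedecahydroazulen-1-yl]oxan-3-yl acetate
Product: 28 (3S,4R,5R)-4-(acetoxymethyl)-2-hydroxy-5-[(1R,3aR,8aS)-1,4,4-trimethyl-8-methylidenedecahydroazulen-1-yl]oxan-3-yl acetate, via prop-1-enyl acetal 27 (not isolated)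
Conditions: [Ir(cod)(PMePh2)2]PF6 (3 mol %, activated with H2, then purged), THF, rt; then 0.1 M HCl, acetone/H2O, rt
Reagents that add atoms: none
Why: Iridium-hydride isomerisation of the allyl ether to the enol ether (terminal allyl reacts much faster than the 1,1-disubstituted alkene) and mild enol ether hydrolysis free the lactol without the strong acid a simple glycoside would need.

**Step 22**
Reactants: 28 (3S,4R,5R)-4-(acetoxymethyl)-2-hydroxy-5-[(1R,3aR,8aS)-1,4,4-trimethyl-8-methylidenedecahydroazulen-1-yl]oxan-3-yl acetate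
Product: 29 (3S,4R,5R)-3-acetoxy-4-(acetoxymethyl)-5-[(1R,3aR,8aS)-1,4,4-trimethyl-8-methylidenedecahydroazulen-1-yl]oxan-2-one
Conditions: Dess–Martin periodinane, NaHCO3, CH2Cl2, rt
Reagents that add atoms: none
Why: Dess–Martin oxidation of the lactol gives the δ-lactone under buffered conditions that leave the acetates, the α-acetoxy centre and the alkene intact.

**Compound list**
1 | 3-methylcyclohex-2-en-1-one | CC1=CC(=O)CCC1 | starting material
2 | lithium 3,3-dimethylcyclohex-1-en-1-olate | [Li+].[O-]C1=CC(C)(C)CCC1 | intermediate (not isolated)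
3 | allyl 3,3-dimethylcyclohex-1-en-1-yl carbonate | C=CCOC(=O)OC1=CC(C)(C)CCC1 | intermediate
4 | (S)-2-allyl-3,3-dimethylcyclohexan-1-one | O=C1CCCC(C)(C)[C@@H]1CC=C | intermediate
5 | (S)-2-(2,2-dimethyl-6-oxocyclohexyl)acetaldehyde | O=C1CCCC(C)(C)[C@@H]1CC=O | intermediate
6 | (S)-2-[2,2-bis(phenylsulfanyl)ethyl]-3,3-dimethylcyclohexan-1-one | O=C1CCCC(C)(C)[C@@H]1CC(Sc2ccccc2)Sc3ccccc3 | intermediate
7 | (1S,2S)-2-[2,2-bis(phenylsulfanyl)ethyl]-3,3-dimethyl-1-[(Z)-prop-1-enyl]cyclohexan-1-ol (major carbinol epimer) | C/C=C\[C@@]1(O)CCCC(C)(C)[C@@H]1CC(Sc2ccccc2)Sc3ccccc3 | intermediate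
8 | trimethylsilyl ether of 7 | C/C=C\[C@@]1(O[Si](C)(C)C)CCCC(C)(C)[C@@H]1CC(Sc2ccccc2)Sc3ccccc3 | intermediate
9 | S-phenyl thionium ion derived from 8 | C/C=C\[C@@]1(O[Si](C)(C)C)CCCC(C)(C)[C@@H]1CC=[S+]c2ccccc2 | intermediate (not isolated)
10 | (3aR,8aR)-1,4,4-trimethyl-2-(phenylsulfanyl)decahydroazulen-8-one, cis-fused | O=C1CCCC(C)(C)[C@@H]2CC(Sc3ccccc3)C(C)[C@H]12 | intermediate
11 | (3aR,8aR)-1,4,4-trimethyl-8-methylidene-2-(phenylsulfanyl)decahydroazulene | C=C1CCCC(C)(C)[C@@H]2CC(Sc3ccccc3)C(C)[C@H]12 | intermediate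
12 | 2-chloro-2-(phenylsulfanyl) analogue of 11 | C=C1CCCC(C)(C)[C@@H]2CC(Cl)(Sc3ccccc3)C(C)[C@H]12 | intermediate (not isolated)
13 | (3aR,8aR)-1,4,4-trimethyl-8-methylidenedecahydroazulen-2-one, cis-fused | C=C1CCCC(C)(C)[C@@H]2CC(=O)C(C)[C@H]12 | intermediate
14 | (3aR,8aS)-1,4,4-trimethyl-8-methylidene-2-(trimethylsilyloxy)-3,3a,4,5,6,7,8,8a-octahydroazulene | C=C1CCCC(C)(C)[C@@H]2CC(O[Si](C)(C)C)=C(C)[C@H]12 | intermediate
15 | D-arabinose | O=C[C@@H](O)[C@H](O)[C@H](O)CO | starting material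
16 | allyl β-D-arabinopyranoside | C=CCO[C@@H]1OC[C@@H](O)[C@@H](O)[C@@H]1O | intermediate
17 | allyl 3,4-O-thiocarbonyl-β-D-arabinopyranoside | C=CCO[C@@H]1OC[C@H]2OC(=S)O[C@H]2[C@@H]1O | intermediate
18 | (2R,3S)-2-(allyloxy)-3,6-dihydro-2H-pyran-3-ol | C=CCO[C@@H]1OCC=C[C@@H]1O | intermediate
19 | (R)-2-(allyloxy)-2H-pyran-3(6H)-one | C=CCO[C@@H]1OCC=CC1=O | intermediate
20 | trimethylsilyl enol ether of the Michael adduct | C=C1CCCC(C)(C)[C@@H]2CC(=O)[C@@](C)([C@@H]3CO[C@@H](OCC=C)C(O[Si](C)(C)C)=C3)[C@H]12 | intermediate (not isolated)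
21 | (2R,4R,5R)-2-(allyloxy)-4-(hydroxymethyl)-5-[(1R,3aR,8aS)-1,4,4-trimethyl-8-methylidene-2-oxodecahydroazulen-1-yl]oxan-3-one | C=C1CCCC(C)(C)[C@@H]2CC(=O)[C@@](C)([C@@H]3CO[C@@H](OCC=C)C(=O)[C@H]3CO)[C@H]12 | intermediate
22 | (2R,3S,4R,5R)-diol from 21 | C=C1CCCC(C)(C)[C@@H]2CC(=O)[C@@](C)([C@@H]3CO[C@@H](OCC=C)[C@@H](O)[C@H]3CO)[C@H]12 | intermediate
23 | diacetate of 22 | C=C1CCCC(C)(C)[C@@H]2CC(=O)[C@@](C)([C@@H]3CO[C@@H](OCC=C)[C@@H](OC(C)=O)[C@H]3COC(C)=O)[C@H]12 | intermediate
24 | cyclopentanol from 23 (carbinol epimers) | C=C1CCCC(C)(C)[C@@H]2CC(O)[C@@](C)([C@@H]3CO[C@@H](OCC=C)[C@@H](OC(C)=O)[C@H]3COC(C)=O)[C@H]12 | intermediate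
25 | O-phenyl thionocarbonate of 24 | C=C1CCCC(C)(C)[C@@H]2CC(OC(=S)Oc4ccccc4)[C@@](C)([C@@H]3CO[C@@H](OCC=C)[C@@H](OC(C)=O)[C@H]3COC(C)=O)[C@H]12 | intermediate
26 | (2R,3S,4R,5R)-4-(acetoxymethyl)-2-(allyloxy)-5-[(1R,3aR,8aS)-1,4,4-trimethyl-8-methylidenedecahydroazulen-1-yl]oxan-3-yl acetate | C=C1CCCC(C)(C)[C@@H]2CC[C@@](C)([C@@H]3CO[C@@H](OCC=C)[C@@H](OC(C)=O)[C@H]3COC(C)=O)[C@H]12 | intermediate
27 | (E)-prop-1-enyl acetal corresponding to 26 | C=C1CCCC(C)(C)[C@@H]2CC[C@@](C)([C@@H]3CO[C@@H](O/C=C/C)[C@@H](OC(C)=O)[C@H]3COC(C)=O)[C@H]12 | intermediate (not isolated)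
28 | lactol (anomers) | C=C1CCCC(C)(C)[C@@H]2CC[C@@](C)([C@@H]3COC(O)[C@@H](OC(C)=O)[C@H]3COC(C)=O)[C@H]12 | intermediate
29 | (3S,4R,5R)-3-acetoxy-4-(acetoxymethyl)-5-[(1R,3aR,8aS)-1,4,4-trimethyl-8-methylidenedecahydroazulen-1-yl]oxan-2-one | C=C1CCCC(C)(C)[C@@H]2CC[C@@](C)([C@@H]3COC(=O)[C@@H](OC(C)=O)[C@H]3COC(C)=O)[C@H]12 | target

**Totals**
Total step count: 22. Longest linear sequence: 18 (steps 1–10, then 15–22); steps 11–14 make the second fragment.

**Three steps most likely to fail**

Step 2 (enantioselectivity for an α-tertiary ketone next to a quaternary carbon may be modest, and the product can racemise). The fallback sets out from 3 and comes back at 4. Allylation of 3 without a chiral ligand (Pd(PPh3)4, THF) gives racemic 2-allyl-3,3-dimethylcyclohexanone F1. Li[HB(s-Bu)3] reduces it to the racemic cis-alcohol F2. DCC/DMAP esterification with (S)-O-acetylmandelic acid gives two diastereomeric esters that are separated on silica: the (1R,2S)-cyclohexyl (S)-O-acetylmandelate F3 is kept and the (1S,2R)-cyclohexyl (S)-O-acetylmandelate F4 is set aside. LiOH hydrolysis of F3 gives (1R,2S)-2-allyl-3,3-dimethylcyclohexan-1-ol F5, and Dess–Martin oxidation returns enantiopure 4.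

Step 15 (a congested quaternary–tertiary bond, double stereodifferentiation, and an acid-sensitive acceptor under silyl-cation catalysis). The fallback sets out from 14 and 19 and comes back at 21. α-Iodination of 19 (I2, pyridine, CH2Cl2) gives the more electrophilic (R)-2-(allyloxy)-4-iodo-2H-pyran-3(6H)-one F6. MeLi cleaves 14 to the regiodefined lithium enolate F7, which is added to F6 at −78 °C in an anionic Michael addition to an α-haloenone, giving the α-iodo ketone adduct F8. SmI2 at −78 °C then converts F8 into its samarium enolate, which is trapped with monomeric formaldehyde (Reformatsky-type aldol) to give 21.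

Step 16 (the borohydride may also attack the cyclopentanone). The fallback sets out from 21 and comes back at 26. Both ketones are reduced on purpose (Li[HB(s-Bu)3] at −78 °C, then NaBH4 at 0 °C) to the triol F9. 2,2-Dimethoxypropane/PPTS forms the six-membered acetonide F10 across the C3 hydroxyl and the hydroxymethyl group, leaving only the cyclopentanol free. PhOC(S)Cl/pyridine gives the thionocarbonate F11, and Bu3SnH/AIBN gives the deoxygenated acetonide F12. 80 % aq. AcOH at 40 °C releases the diol F13, and Ac2O/pyridine gives 26.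

**Further compounds**
F1 | step 2 | racemic 2-allyl-3,3-dimethylcyclohexan-1-one | C=CCC1C(=O)CCCC1(C)C
F2 | step 2 | racemic cis-2-allyl-3,3-dimethylcyclohexan-1-ol (relative configuration shown) | O[C@@H]1CCCC(C)(C)[C@@H]1CC=C
F3 | step 2 | (1R,2S)-2-allyl-3,3-dimethylcyclohexyl (S)-O-acetylmandelate | CC(=O)O[C@@H](c1ccccc1)C(=O)O[C@@H]1CCCC(C)(C)[C@@H]1CC=C
F4 | step 2 | (1S,2R)-2-allyl-3,3-dimethylcyclohexyl (S)-O-acetylmandelate | CC(=O)O[C@@H](c1ccccc1)C(=O)O[C@H]1CCCC(C)(C)[C@H]1CC=C
F5 | step 2 | (1R,2S)-2-allyl-3,3-dimethylcyclohexan-1-ol | O[C@@H]1CCCC(C)(C)[C@@H]1CC=C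
F6 | step 15 | (R)-2-(allyloxy)-4-iodo-2H-pyran-3(6H)-one | C=CCO[C@@H]1OCC=C(I)C1=O
F7 | step 15 | lithium enolate corresponding to 14 | C=C1CCCC(C)(C)[C@@H]2CC([O-])=C(C)[C@H]12.[Li+]
F8 | step 15 | α-iodo ketone Michael adduct (iodide epimers) | C=C1CCCC(C)(C)[C@@H]2CC(=O)[C@@](C)([C@@H]3CO[C@@H](OCC=C)C(=O)C3I)[C@H]12
F9 | step 16 | triol from 21 (cyclopentanol epimers) | C=C1CCCC(C)(C)[C@@H]2CC(O)[C@@](C)([C@@H]3CO[C@@H](OCC=C)[C@@H](O)[C@H]3CO)[C@H]12
F10 | step 16 | acetonide of F9 | C=C1CCCC(C)(C)[C@@H]2CC(O)[C@@](C)([C@@H]3CO[C@@H](OCC=C)[C@H]4OC(C)(C)OC[C@@H]34)[C@H]12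
F11 | step 16 | O-phenyl thionocarbonate of F10 | C=C1CCCC(C)(C)[C@@H]2CC(OC(=S)Oc5ccccc5)[C@@](C)([C@@H]3CO[C@@H](OCC=C)[C@H]4OC(C)(C)OC[C@@H]34)[C@H]12
F12 | step 16 | deoxygenated acetonide | C=C1CCCC(C)(C)[C@@H]2CC[C@@](C)([C@@H]3CO[C@@H](OCC=C)[C@H]4OC(C)(C)OC[C@@H]34)[C@H]12
F13 | step 16 | deoxygenated diol | C=C1CCCC(C)(C)[C@@H]2CC[C@@](C)([C@@H]3CO[C@@H](OCC=C)[C@@H](O)[C@H]3CO)[C@H]12
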